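The target is disconnected as a folded polyketide. Ring A (C4a, C5, C6, C7, C8, C8a) bears oxygen at C6 and C8 and the C1 carboxyl on C8a, a resorcylate, whereas the only stereocentre, C3, sits outside ring A on the C4 arm. Step 11 exploits this in one pot: a diketo-dioxinone is opened by methanol to a triketo ester, base forges bond C8a–C4a with aromatisation of ring A, and acid closes lactone ring B through C1–O2. The precursor is a 2,2-dimethyl-1,3-dioxin-4-one whose 2,4-dioxoalkyl chain carries the (R)-C3 carbinol as a triethylsilyl ether and the side-chain ketone as a dioxolane; C3 is set earlier by hydrogenation with RuCl2[(R)-BINAP].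

Key step: step 11

Remark: locants C1 to C8a are those of the isochroman-1-one core of the target; pentylmagnesium bromide is taken as the purchased ethereal solution (equivalent to 1-bromopentane and magnesium).

Step 1
Reactants: 1 cycloheptanone; 2 pentylmagnesium bromide
Product: 3 1-pentylcycloheptan-1-ol
Conditions: C5H11MgBr (1.2 equiv), Et2O, 0 °C to rt; 1 M aq. HCl, 0 °C
Reagents that add atoms: none
Why: Grignard 1,2-addition of the pentyl nucleophile to the ketone should give the tertiary alcohol, which has no stereocentre because the ring is symmetrical.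

Step 2
Reactants: 3 1-pentylcycloheptan-1-ol
Product: 4 1-pentylcyclohept-1-ene
Conditions: TsOH·H2O (cat.), toluene, reflux, Dean–Stark
Reagents that add atoms: none
Why: Acid-catalysed E1 dehydration under equilibrating conditions should favour the endocyclic trisubstituted alkene (Zaitsev product), and any exocyclic isomer is purged after step 3 because it is cleaved to neutral cycloheptanone and volatile pentanoic acid.

Step 3
Reactants: 4 1-pentylcyclohept-1-ene
Product: 5 7-oxododecanoic acid
Conditions: RuCl3·xH2O (cat.), NaIO4 (4 equiv), MeCN/EtOAc/H2O, rt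
Reagents that add atoms: sodium periodate, [Na+].[O-]I(=O)(=O)=O (net source of the three new oxygen atoms, transferred through RuO4)
Why: RuO4-catalysed oxidative cleavage of the trisubstituted C=C bond should give the ketone at the pentyl-bearing carbon and the carboxylic acid at the CH carbon, opening the seven-membered ring to the C12 keto acid.

Step 4
Reactants: 5 7-oxododecanoic acid; 6 Meldrum's acid (2,2-dimethyl-1,3-dioxane-4,6-dione)
Product: 8 methyl 3,9-dioxotetradecanoate, via acyl Meldrum's acid 7 (not isolated)
Conditions: DCC, DMAP, CH2Cl2, 0 °C to rt; filter, acid wash; then MeOH, reflux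
Reagents that add atoms: methanol, CO
Why: Carbodiimide-mediated C-acylation of Meldrum's acid followed by methanolysis of the adduct through its acylketene (Meldrum's acid β-keto ester homologation) should add the two-carbon ester unit with loss of acetone and CO2, the isolated C9 ketone being a spectator.

Step 5
Reactants: 8 methyl 3,9-dioxotetradecanoate
Product: 9 methyl (R)-3-hydroxy-9-oxotetradecanoate
Conditions: RuCl2[(R)-BINAP] (0.5 mol %), H2 (5 bar), MeOH, 50 °C
Reagents that add atoms: none
Why: Noyori asymmetric hydrogenation, in which the β-keto ester binds ruthenium as a chelate and hydride is delivered to the ketone face selected by the (R)-BINAP ligand, should give the (R)-carbinol, while the non-chelating C9 dialkyl ketone should not be reduced by this diamine-free catalyst.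

Step 6
Reactants: 9 methyl (R)-3-hydroxy-9-oxotetradecanoate
Product: 10 methyl (R)-3-hydroxy-8-(2-pentyl-1,3-dioxolan-2-yl)octanoate
Conditions: HOCH2CH2OH (5 equiv), PPTS (cat.), benzene, reflux, Dean–Stark
Reagents that add atoms: ethylene glycol, OCCO
Why: Acid-catalysed ketalisation with azeotropic removal of water should protect the only ketone under a pyridinium acid too mild to dehydrate the β-hydroxy ester, and any ester exchange with the diol would be harmless because step 7 converts either ester into the same amide.

Step 7
Reactants: 10 methyl (R)-3-hydroxy-8-(2-pentyl-1,3-dioxolan-2-yl)octanoate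
Product: 11 (R)-3-hydroxy-N-methoxy-N-methyl-8-(2-pentyl-1,3-dioxolan-2-yl)octanamide
Conditions: MeNH(OMe)·HCl, iPrMgCl, THF, −20 to 0 °C
Reagents that add atoms: N,O-dimethylhydroxylamine hydrochloride, CNOC.Cl
Why: Aminolysis of the ester by the chloromagnesium amide of N,O-dimethylhydroxylamine (Weinreb amide formation) should proceed at low temperature with the C3 oxygen held as its magnesium alkoxide, which suppresses β-elimination and leaves the stereocentre and the dioxolane untouched.

Step 8
Reactants: 11 (R)-3-hydroxy-N-methoxy-N-methyl-8-(2-pentyl-1,3-dioxolan-2-yl)octanamide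
Product: 12 (R)-N-methoxy-N-methyl-8-(2-pentyl-1,3-dioxolan-2-yl)-3-(triethylsilyloxy)octanamide
Conditions: Et3SiCl, imidazole, DMF, 0 °C to rt
Reagents that add atoms: chlorotriethylsilane, CC[Si](Cl)(CC)CC
Why: Imidazole-promoted silylation of the secondary alcohol (silyl ether protection) should be clean under basic conditions that affect neither the dioxolane nor the amide.

Step 9
Reactants: 13 2,2,6-trimethyl-4H-1,3-dioxin-4-one; 14 acetyl chloride
Product: 15 2,2-dimethyl-6-(2-oxopropyl)-4H-1,3-dioxin-4-one
Conditions: 13 (2 equiv), LiN(SiMe3)2 (2 equiv), THF, −78 °C; then 14 (1 equiv); 1 M aq. HCl quench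
Reagents that add atoms: none
Why: γ-Deprotonation of the dioxinone gives the lithium dienolate, which should undergo C-acylation at the γ-carbon by the acid chloride (crossed Claisen-type acylation), the second equivalent of dienolate taking up the acidic proton of the β-keto product.

Step 10
Reactants: 15 2,2-dimethyl-6-(2-oxopropyl)-4H-1,3-dioxin-4-one; 12 (R)-N-methoxy-N-methyl-8-(2-pentyl-1,3-dioxolan-2-yl)-3-(triethylsilyloxy)octanamide
Product: 16 (R)-2,2-dimethyl-6-[2,4-dioxo-11-(2-pentyl-1,3-dioxolan-2-yl)-6-(triethylsilyloxy)undecyl]-4H-1,3-dioxin-4-one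
Conditions: 15 (2.2 equiv), LiN(iPr)2 (4.4 equiv), THF, −78 °C; then 12, −78 to −40 °C; AcOH quench at −78 °C; short silica plug
Reagents that add atoms: none
Why: Double deprotonation of the β-keto-dioxinone gives a dianion that should react at its more basic terminal carbon with the Weinreb amide (γ-acylation of a 1,3-dicarbonyl dianion, Weinreb ketone synthesis), the chelated tetrahedral adduct preventing over-addition and collapsing on the acetic acid quench to the 1,3-diketone without touching C3.

Step 11
Reactants: 16 (R)-2,2-dimethyl-6-[2,4-dioxo-11-(2-pentyl-1,3-dioxolan-2-yl)-6-(triethylsilyloxy)undecyl]-4H-1,3-dioxin-4-one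
Product: 20 (R)-6,8-dihydroxy-3-(6-oxoundecyl)isochroman-1-one, via acylketene 17 (not isolated), via triketo methyl ester 18 (not isolated), via resorcylate ester 19 (not isolated)
Conditions: MeOH (10 equiv), PhMe, 110 °C, sealed tube; then Cs2CO3, MeOH, rt; then 3 M aq. HCl, THF/MeOH, rt to 45 °C
Reagents that add atoms: water, O (oxygen of the side-chain ketone, through hydrolysis of the dioxolane); methanol, CO (enters 18 and 19 and is lost again in the lactonisation)
Why: At 110 °C dioxinone 16 should lose acetone by retro-hetero-Diels–Alder fragmentation and the acylketene 17 is captured by the excess methanol as the 3,5,7-trioxo ester 18; Cs2CO3 then ionises the C8a methylene between the ester and the C8 ketone, which adds to the C4a ketone, and loss of water with enolisation gives ring A as resorcylate 19. The closest known reaction type is the biomimetic aldol aromatisation of 3,5,7-triketo esters generated from diketo-dioxinones, followed by acid-induced lactonisation of the resulting 2-(2-hydroxyalkyl)benzoate. Ring A closes in a 6-(enolexo)-exo-trig aldol through bond C8a–C4a, and ring B closes in a 6-exo-trig acyl substitution in which the C3 hydroxyl, freed from its silyl ether by aqueous HCl, displaces methanol from C1 to form bond C1–O2, while the same acid hydrolyses the dioxolane to the side-chain ketone. No stereocentre is formed: C3 is a non-enolisable carbinol carbon whose C–O bond is never broken, so the (R) configuration set in step 5 is carried into the lactone. The step needs the C8a-to-C4a aldol to win over Claisen closure onto the ester, pyranone formation by oxygen attack on the ketene or ester, and β-elimination of the C3 silyloxy group; the mild carbonate base ionises only the doubly activated C8a, C7 and C5 methylenes (so C4 stays protonated), only C8a can reach a ketone through a six-membered transition state that ends in an arene, excess methanol outruns intramolecular ketene capture, and the silyl ether keeps the C3 oxygen from adding to the ketones.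

Step 12
Reactants: 20 (R)-6,8-dihydroxy-3-(6-oxoundecyl)isochroman-1-one
Product: 21 (R)-8-hydroxy-6-methoxy-3-(6-oxoundecyl)isochroman-1-one
Conditions: MeI (1.1 equiv), K2CO3 (1.1 equiv), acetone, rt
Reagents that add atoms: iodomethane, CI
Why: Williamson O-methylation should occur only at the C6 phenol, the more acidic hydroxyl para to the lactone carbonyl, because the C8 hydroxyl is held in an intramolecular hydrogen bond to the C1 carbonyl and is not alkylated by a weak carbonate base with one equivalent of iodomethane.

Compound list
1 | cycloheptanone | O=C1CCCCCC1 | starting material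
2 | pentylmagnesium bromide | CCCCC[Mg]Br | starting material
3 | 1-pentylcycloheptan-1-ol | CCCCCC1(O)CCCCCC1 | intermediate
4 | 1-pentylcyclohept-1-ene | CCCCCC1=CCCCCC1 | intermediate
5 | 7-oxododecanoic acid | CCCCCC(=O)CCCCCC(=O)O | intermediate
6 | Meldrum's acid (2,2-dimethyl-1,3-dioxane-4,6-dione) | CC1(C)OC(=O)CC(=O)O1 | starting material
7 | 5-(1-hydroxy-7-oxododecylidene)-2,2-dimethyl-1,3-dioxane-4,6-dione | CCCCCC(=O)CCCCCC(O)=C1C(=O)OC(C)(C)OC1=O | intermediate (not isolated)
8 | methyl 3,9-dioxotetradecanoate | CCCCCC(=O)CCCCCC(=O)CC(=O)OC | intermediate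
9 | methyl (R)-3-hydroxy-9-oxotetradecanoate | CCCCCC(=O)CCCCC[C@@H](O)CC(=O)OC | intermediate
10 | methyl (R)-3-hydroxy-8-(2-pentyl-1,3-dioxolan-2-yl)octanoate | CCCCCC1(OCCO1)CCCCC[C@@H](O)CC(=O)OC | intermediate
11 | (R)-3-hydroxy-N-methoxy-N-methyl-8-(2-pentyl-1,3-dioxolan-2-yl)octanamide | CCCCCC1(OCCO1)CCCCC[C@@H](O)CC(=O)N(C)OC | intermediate
12 | (R)-N-methoxy-N-methyl-8-(2-pentyl-1,3-dioxolan-2-yl)-3-(triethylsilyloxy)octanamide | CCCCCC1(OCCO1)CCCCC[C@@H](O[Si](CC)(CC)CC)CC(=O)N(C)OC | intermediate
13 | 2,2,6-trimethyl-4H-1,3-dioxin-4-one | CC1=CC(=O)OC(C)(C)O1 | starting material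
14 | acetyl chloride | CC(=O)Cl | starting material
15 | 2,2-dimethyl-6-(2-oxopropyl)-4H-1,3-dioxin-4-one | CC(=O)CC1=CC(=O)OC(C)(C)O1 | intermediate
16 | (R)-2,2-dimethyl-6-[2,4-dioxo-11-(2-pentyl-1,3-dioxolan-2-yl)-6-(triethylsilyloxy)undecyl]-4H-1,3-dioxin-4-one | CCCCCC1(OCCO1)CCCCC[C@@H](O[Si](CC)(CC)CC)CC(=O)CC(=O)CC2=CC(=O)OC(C)(C)O2 | intermediate (precursor of the key step)
17 | (R)-14-(2-pentyl-1,3-dioxolan-2-yl)-9-(triethylsilyloxy)tetradec-1-ene-1,3,5,7-tetrone (acylketene) | CCCCCC1(OCCO1)CCCCC[C@@H](O[Si](CC)(CC)CC)CC(=O)CC(=O)CC(=O)C=C=O | intermediate (not isolated)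
18 | methyl (R)-3,5,7-trioxo-14-(2-pentyl-1,3-dioxolan-2-yl)-9-(triethylsilyloxy)tetradecanoate | CCCCCC1(OCCO1)CCCCC[C@@H](O[Si](CC)(CC)CC)CC(=O)CC(=O)CC(=O)CC(=O)OC | intermediate (not isolated)
19 | methyl 2,4-dihydroxy-6-[(R)-7-(2-pentyl-1,3-dioxolan-2-yl)-2-(triethylsilyloxy)heptyl]benzoate | CCCCCC1(OCCO1)CCCCC[C@@H](O[Si](CC)(CC)CC)Cc2cc(O)cc(O)c2C(=O)OC | intermediate (not isolated)
20 | (R)-6,8-dihydroxy-3-(6-oxoundecyl)isochroman-1-one | CCCCCC(=O)CCCCC[C@@H]1Cc2cc(O)cc(O)c2C(=O)O1 | intermediate (product of the key step)
21 | (R)-8-hydroxy-6-methoxy-3-(6-oxoundecyl)isochroman-1-one | CCCCCC(=O)CCCCC[C@@H]1Cc2cc(OC)cc(O)c2C(=O)O1 | target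

Total step count: 12. Longest linear sequence: 11 steps (steps 1 to 8, then 10, 11 and 12, from cycloheptanone); step 9 is a one-step side branch.

Steps most likely to fail

Step 11. The cascade may go astray in several ways: the ketene may be captured internally by a diketone enol oxygen, the base stage may close the triketo ester by oxygen attack or by Claisen attack on the ester, the silyloxy group may be lost by β-elimination, or the ester-to-lactone exchange may stall in acid. The fallback avoids the ketene altogether and sets out from 16. Treatment with Et3N in CH2Cl2 at rt should let the dioxinone α-carbon (the future C8a) add to the C4a ketone and, after dehydration, give the acetonide-protected resorcylate 7-hydroxy-2,2-dimethyl-5-[(R)-7-(2-pentyl-1,3-dioxolan-2-yl)-2-(triethylsilyloxy)heptyl]-4H-benzo[d][1,3]dioxin-4-one F1. Bu4NF in THF should then remove the silyl group, and the C3 alkoxide should open the benzodioxinone intramolecularly with loss of acetone to give (R)-6,8-dihydroxy-3-[5-(2-pentyl-1,3-dioxolan-2-yl)pentyl]isochroman-1-one F2. Brief treatment with 1 M aq. HCl in THF should hydrolyse the dioxolane, and the route is rejoined at 20.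

Step 10. Proton transfer may outrun C-acylation, since the dianion can act as a base toward the α-methylene of the amide, and the resulting amide enolate may expel the silyloxy group. The fallback replaces acylation by aldol addition and oxidation and sets out from 12. Reduction with iBu2AlH in THF at −78 °C should give (R)-8-(2-pentyl-1,3-dioxolan-2-yl)-3-(triethylsilyloxy)octanal F3. The dianion of 15 (LiN(iPr)2, THF, −78 °C) should add to this aldehyde to give 6-[(6R)-4-hydroxy-2-oxo-11-(2-pentyl-1,3-dioxolan-2-yl)-6-(triethylsilyloxy)undecyl]-2,2-dimethyl-4H-1,3-dioxin-4-one F4 as a mixture of carbinol epimers, which is of no consequence. Oxidation with Dess–Martin periodinane (NaHCO3, CH2Cl2) should then return the route to 16.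

Step 6. Ester exchange or oligomerisation through the free carbinol may compete, or ketalisation may be slow under an acid weak enough to spare the β-hydroxy ester. The fallback reverses the order of protection and uses aprotic dioxolanation, setting out from 9. Silylation (Et3SiCl, imidazole, CH2Cl2) should give methyl (R)-9-oxo-3-(triethylsilyloxy)tetradecanoate F5. Treatment with Me3SiOCH2CH2OSiMe3 and catalytic Me3SiOTf in CH2Cl2 at −78 °C should give methyl (R)-8-(2-pentyl-1,3-dioxolan-2-yl)-3-(triethylsilyloxy)octanoate F6. Amidation with MeNH(OMe)·HCl and iPrMgCl in THF at −20 °C should then rejoin the route at 12.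

Further compounds
F1 | step 11 | 7-hydroxy-2,2-dimethyl-5-[(R)-7-(2-pentyl-1,3-dioxolan-2-yl)-2-(triethylsilyloxy)heptyl]-4H-benzo[d][1,3]dioxin-4-one | CCCCCC1(OCCO1)CCCCC[C@@H](O[Si](CC)(CC)CC)Cc2cc(O)cc3OC(C)(C)OC(=O)c23
F2 | step 11 | (R)-6,8-dihydroxy-3-[5-(2-pentyl-1,3-dioxolan-2-yl)pentyl]isochroman-1-one | CCCCCC1(OCCO1)CCCCC[C@@H]2Cc3cc(O)cc(O)c3C(=O)O2
F3 | step 10 | (R)-8-(2-pentyl-1,3-dioxolan-2-yl)-3-(triethylsilyloxy)octanal | CCCCCC1(OCCO1)CCCCC[C@@H](O[Si](CC)(CC)CC)CC=O
F4 | step 10 | 6-[(6R)-4-hydroxy-2-oxo-11-(2-pentyl-1,3-dioxolan-2-yl)-6-(triethylsilyloxy)undecyl]-2,2-dimethyl-4H-1,3-dioxin-4-one | CCCCCC1(OCCO1)CCCCC[C@@H](O[Si](CC)(CC)CC)CC(O)CC(=O)CC2=CC(=O)OC(C)(C)O2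
F5 | step 6 | methyl (R)-9-oxo-3-(triethylsilyloxy)tetradecanoate | CCCCCC(=O)CCCCC[C@@H](O[Si](CC)(CC)CC)CC(=O)OC
F6 | step 6 | methyl (R)-8-(2-pentyl-1,3-dioxolan-2-yl)-3-(triethylsilyloxy)octanoate | CCCCCC1(OCCO1)CCCCC[C@@H](O[Si](CC)(CC)CC)CC(=O)OC
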